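**Retrosynthetic overview**

- The target is the (2R,3R)-3-acetate of 5,7-dihydroxy-6-prenylflavanone (flavanone numbering: O1, C2, C3, C4, C4a, C5–C8, C8a); the last step frees the C7 hydroxyl from silyl ether 24.
- The strategy rests on ring A (C4a, C5–OH, C6–prenyl, C7–O, C8–H, C8a–O1). The prenyl carbon C6 sits between two oxygenated carbons and the C5 hydroxyl is peri to the C4 ketone, which is the pattern a vinylketene and a siloxyalkyne give. Ring A is cut at C5–C6, C7–C8 and C4a–C5 into diazo ketone 13 and siloxyalkyne 19.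
- 13 comes from acid 11 and tert-butyl ester 10. The C3 acetate is set by Mn(OAc)3 acetoxylation of dihydropyranone 9, trans to the C2 phenyl. 9 comes from oxalate Claisen condensation and cyclodehydration of methyl ketone 4, made from hydroxy ester 1, which supplies C2.
- 19 comes from prenyl bromide and HC≡CMgBr, then oxidation of the acetylide to the ynolate and O-silylation.
- Ring order: ring B (phenyl) is bought, ring C (dihydropyranone) closes in step 5, ring A closes last in step 11.

Key step: step 11

Assumption: ethyl (S)-3-hydroxy-3-phenylpropanoate (1) is taken as a commercial, enantiopure compound. Its (S) centre has the spatial arrangement of C2 of the target; the descriptor becomes (R) in step 6 only because the oxygenated C3 then outranks phenyl.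

**Route**

Step 1
Reactants: 1 ethyl (S)-3-hydroxy-3-phenylpropanoate
Product: 2 ethyl (S)-3-phenyl-3-(triethylsilyloxy)propanoate
Conditions: Et3SiCl, imidazole, CH2Cl2, 0 °C → rt
Reagents that add atoms: chlorotriethylsilane, CC[Si](Cl)(CC)CC
Why: Routine O-silylation of a secondary benzylic alcohol; the triethylsilyl ether blocks retro-aldol and O-acylation in the basic steps 2–4 and is later removed by mild acid, and the stereocentre is not touched.

Step 2
Reactants: 2 ethyl (S)-3-phenyl-3-(triethylsilyloxy)propanoate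
Product: 3 (S)-N-methoxy-N-methyl-3-phenyl-3-(triethylsilyloxy)propanamide
Conditions: MeNH(OMe)·HCl, iPrMgCl, THF, −20 → 0 °C
Reagents that add atoms: N,O-dimethylhydroxylamine hydrochloride, CNOC.Cl
Why: Aminolysis of the ester by the magnesium amide gives the Weinreb amide at low temperature, where β-elimination of the silyloxy group should not compete.

Step 3
Reactants: 3 (S)-N-methoxy-N-methyl-3-phenyl-3-(triethylsilyloxy)propanamide
Product: 4 (S)-4-phenyl-4-(triethylsilyloxy)butan-2-one
Conditions: MeMgBr, THF, 0 °C; aq. NH4Cl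
Reagents that add atoms: methylmagnesium bromide, C[Mg]Br
Why: Weinreb ketone synthesis; the chelated tetrahedral adduct persists until work-up, so addition should stop at the methyl ketone.

Step 4
Reactants: 4 (S)-4-phenyl-4-(triethylsilyloxy)butan-2-one; 5 di-tert-butyl oxalate
Product: 6 tert-butyl (S)-2,4-dioxo-6-phenyl-6-(triethylsilyloxy)hexanoate
Conditions: LiN(SiMe3)2, THF, −78 °C; then 5, −78 → −20 °C; aq. NH4Cl
Reagents that add atoms: none
Why: Crossed Claisen condensation; kinetic deprotonation at the methyl group and acylation by the non-enolisable oxalate give the 2,4-diketo ester, held as its stabilised enolate until the cold quench.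

Step 5
Reactants: 6 tert-butyl (S)-2,4-dioxo-6-phenyl-6-(triethylsilyloxy)hexanoate
Product: 9 tert-butyl (S)-4-oxo-2-phenyl-3,4-dihydro-2H-pyran-6-carboxylate, via hydroxy diketo ester 7 (not isolated), via cyclic hemiketal 8 (not isolated)
Conditions: TsOH·H2O (cat.), wet CH2Cl2, rt
Reagents that add atoms: none
Why: Catalytic acid cleaves the silyl ether, the freed hydroxyl adds to the keto ester carbonyl (6-exo-trig) and the hemiketal dehydrates to the conjugated dihydropyranone (cyclodehydration of a δ-hydroxy-1,3-diketone); the tert-butyl ester should survive catalytic acid at rt and the C2 centre is not involved.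

Step 6
Reactants: 9 tert-butyl (S)-4-oxo-2-phenyl-3,4-dihydro-2H-pyran-6-carboxylate
Product: 10 tert-butyl (2R,3R)-3-acetoxy-4-oxo-2-phenyl-3,4-dihydro-2H-pyran-6-carboxylate
Conditions: Mn(OAc)3·2H2O, benzene, reflux (Dean–Stark)
Reagents that add atoms: manganese triacetate dihydrate, CC(=O)[O-].CC(=O)[O-].CC(=O)[O-].[Mn+3].O.O
Why: α'-Acetoxylation of an enone by Mn(OAc)3, a reaction known for 2-substituted 2,3-dihydro-4H-pyran-4-ones: the trivalent manganese enolate at C3 is oxidised and acetate is delivered to the face opposite the C2 phenyl, so the new C3 centre should be trans (substrate control), which is also the more stable diequatorial epimer.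

Step 7
Reactants: 10 tert-butyl (2R,3R)-3-acetoxy-4-oxo-2-phenyl-3,4-dihydro-2H-pyran-6-carboxylate
Product: 11 (2R,3R)-3-acetoxy-4-oxo-2-phenyl-3,4-dihydro-2H-pyran-6-carboxylic acid
Conditions: CF3CO2H, CH2Cl2, 0 °C → rt
Reagents that add atoms: none
Why: Acidolysis of the tert-butyl ester with loss of isobutene; acetate, enone and both stereocentres are stable to anhydrous acid, whereas saponification would open the ring by E1cB loss of O1.

Step 8
Reactants: 11 (2R,3R)-3-acetoxy-4-oxo-2-phenyl-3,4-dihydro-2H-pyran-6-carboxylic acid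
Product: 13 (2R,3R)-6-(2-diazoacetyl)-4-oxo-2-phenyl-3,4-dihydro-2H-pyran-3-yl acetate, via acid chloride 12 (not isolated)
Conditions: (COCl)2, DMF (cat.), CH2Cl2, 0 °C → rt; evaporate; CH2N2 (3 equiv), Et2O/CH2Cl2, −20 → 0 °C, dark
Reagents that add atoms: oxalyl chloride, ClC(=O)C(=O)Cl (chlorine of 12 only); diazomethane, C=[N+]=[N-]
Why: Acylation of diazomethane by the acid chloride (first stage of the Arndt–Eistert sequence), with a second equivalent of diazomethane taking up HCl; no base is present, so the C3 centre and the ring are not endangered, and acylation at low temperature should outrun dipolar addition to the trisubstituted ring alkene.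

Step 9
Reactants: 14 1-bromo-3-methylbut-2-ene (prenyl bromide); 15 ethynylmagnesium bromide
Product: 16 5-methylhex-4-en-1-yne
Conditions: HC≡CMgBr (THF solution), CuCl (cat.), THF, 0 → 45 °C
Reagents that add atoms: none
Why: Copper-catalysed coupling of an alkynyl Grignard reagent with an allylic bromide; attack at the unhindered primary carbon should give the linear 1,4-enyne.

Step 10
Reactants: 16 5-methylhex-4-en-1-yne
Product: 19 triisopropyl(5-methylhex-4-en-1-ynyloxy)silane, via lithium acetylide 17 (not isolated), via lithium ynolate 18 (not isolated)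
Conditions: n-BuLi, THF, −78 °C; LiOOtBu (from t-BuOOH and LiN(SiMe3)2), −78 → 0 °C; iPr3SiOTf, −78 → 0 °C
Reagents that add atoms: n-butyllithium, [Li]CCCC (lithium of 17 and 18 only); lithium tert-butylperoxide, [Li]OOC(C)(C)C (made from tert-butyl hydroperoxide, CC(C)(C)OO; gives the ynolate oxygen); triisopropylsilyl triflate, CC(C)[Si](OS(=O)(=O)C(F)(F)F)(C(C)C)C(C)C
Why: Electrophilic oxygenation of a lithium acetylide by the lithium peroxide gives the ynolate, and the bulky silyl triflate silylates it on oxygen to the siloxyalkyne; the trisubstituted alkene is inert to the peroxide anion.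

Step 11
Reactants: 13 (2R,3R)-6-(2-diazoacetyl)-4-oxo-2-phenyl-3,4-dihydro-2H-pyran-3-yl acetate; 19 triisopropyl(5-methylhex-4-en-1-ynyloxy)silane
Product: 24 (2R,3R)-5-hydroxy-6-(3-methylbut-2-enyl)-4-oxo-2-phenyl-7-(triisopropylsilyloxy)chroman-3-yl acetate, via vinylketene 20 (not isolated), via cyclobutenone 21 (not isolated), via dienylketene 22 (not isolated), via cyclohexadienone 23 (not isolated)
Conditions: 19 (2 equiv), hν (254 nm, low-pressure Hg lamp, Vycor), degassed ClCH2CH2Cl, rt; then 80 °C
Reagents that add atoms: none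
Why: Light expels N2 from 13 and Wolff rearrangement gives vinylketene 20, whose electrophilic ketene carbon is attacked by the nucleophilic, prenyl-bearing carbon of 19 in a [2+2] addition to cyclobutenone 21 (C5–C6 and C7–C8 formed), and 4π electrocyclic opening (light or 80 °C) then gives dienylketene 22. Ring A is closed by thermal 6π electrocyclisation of 22, the ketene carbon bonding to pyranone C5 (C4a–C5), and cyclohexadienone 23 aromatises by enolisation of its C4a hydrogen, which lies between two carbonyl groups. The closest known reaction type is the Danheiser benzannulation in its photochemical Wolff variant, run with α,β-unsaturated α'-diazo ketones and trialkylsiloxyalkynes; 13 belongs to that class, although a diazo ketone on a ring enone of this kind has not been tried. No new stereocentre is formed: the sp3 centres of 21 and 23 are transient, and C2 and C3 are not touched under these neutral conditions. The step needs regioselectivity (prenyl at C6 between the two oxygenated carbons), which the polarity of ketene and ynol ether secures, and chemoselectivity, secured by the much higher ketenophilicity of the siloxyalkyne than of the prenyl alkene and by the hydrogen bond of the new C5 hydroxyl to the C4 ketone, which disfavours its acylation by ketene.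

Step 12
Reactants: 24 (2R,3R)-5-hydroxy-6-(3-methylbut-2-enyl)-4-oxo-2-phenyl-7-(triisopropylsilyloxy)chroman-3-yl acetate
Product: 25 (2R,3R)-5,7-dihydroxy-6-(3-methylbut-2-enyl)-4-oxo-2-phenylchroman-3-yl acetate
Conditions: Bu4NF, AcOH, THF, 0 °C
Reagents that add atoms: none
Why: Fluoride cleaves the aryl silyl ether, and the acetic acid buffer keeps the medium from becoming basic, so the acetate, the C3 centre and the ring (C2) should be preserved.

**Compound list**

1 | ethyl (S)-3-hydroxy-3-phenylpropanoate | CCOC(=O)C[C@H](O)c1ccccc1 | starting material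
2 | ethyl (S)-3-phenyl-3-(triethylsilyloxy)propanoate | CCOC(=O)C[C@H](O[Si](CC)(CC)CC)c1ccccc1 | intermediate
3 | (S)-N-methoxy-N-methyl-3-phenyl-3-(triethylsilyloxy)propanamide | CON(C)C(=O)C[C@H](O[Si](CC)(CC)CC)c1ccccc1 | intermediate
4 | (S)-4-phenyl-4-(triethylsilyloxy)butan-2-one | CC(=O)C[C@H](O[Si](CC)(CC)CC)c1ccccc1 | intermediate
5 | di-tert-butyl oxalate | CC(C)(C)OC(=O)C(=O)OC(C)(C)C | starting material
6 | tert-butyl (S)-2,4-dioxo-6-phenyl-6-(triethylsilyloxy)hexanoate (largely enolised) | CC(C)(C)OC(=O)C(=O)CC(=O)C[C@H](O[Si](CC)(CC)CC)c1ccccc1 | intermediate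
7 | tert-butyl (S)-6-hydroxy-2,4-dioxo-6-phenylhexanoate (not isolated) | CC(C)(C)OC(=O)C(=O)CC(=O)C[C@H](O)c1ccccc1 | intermediate
8 | tert-butyl (6S)-2-hydroxy-4-oxo-6-phenyltetrahydro-2H-pyran-2-carboxylate (cyclic hemiketal, both C2 epimers, not isolated) | CC(C)(C)OC(=O)C1(O)CC(=O)C[C@@H](c2ccccc2)O1 | intermediate
9 | tert-butyl (S)-4-oxo-2-phenyl-3,4-dihydro-2H-pyran-6-carboxylate | CC(C)(C)OC(=O)C1=CC(=O)C[C@@H](c2ccccc2)O1 | intermediate
10 | tert-butyl (2R,3R)-3-acetoxy-4-oxo-2-phenyl-3,4-dihydro-2H-pyran-6-carboxylate | CC(=O)O[C@H]1C(=O)C=C(C(=O)OC(C)(C)C)O[C@@H]1c1ccccc1 | intermediate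
11 | (2R,3R)-3-acetoxy-4-oxo-2-phenyl-3,4-dihydro-2H-pyran-6-carboxylic acid | CC(=O)O[C@H]1C(=O)C=C(C(=O)O)O[C@@H]1c1ccccc1 | intermediate
12 | (2R,3R)-3-acetoxy-4-oxo-2-phenyl-3,4-dihydro-2H-pyran-6-carbonyl chloride (not isolated) | CC(=O)O[C@H]1C(=O)C=C(C(=O)Cl)O[C@@H]1c1ccccc1 | intermediate
13 | (2R,3R)-6-(2-diazoacetyl)-4-oxo-2-phenyl-3,4-dihydro-2H-pyran-3-yl acetate | CC(=O)O[C@H]1C(=O)C=C(C(=O)C=[N+]=[N-])O[C@@H]1c1ccccc1 | intermediate
14 | 1-bromo-3-methylbut-2-ene (prenyl bromide) | CC(C)=CCBr | starting material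
15 | ethynylmagnesium bromide | C#C[Mg]Br | starting material
16 | 5-methylhex-4-en-1-yne | CC(C)=CCC#C | intermediate
17 | (5-methylhex-4-en-1-ynyl)lithium (not isolated) | [Li]C#CCC=C(C)C | intermediate
18 | lithium 5-methylhex-4-en-1-yn-1-olate (not isolated) | [Li]OC#CCC=C(C)C | intermediate
19 | triisopropyl(5-methylhex-4-en-1-ynyloxy)silane | CC(C)=CCC#CO[Si](C(C)C)(C(C)C)C(C)C | intermediate
20 | (2R,3R)-4-oxo-6-(2-oxoethenyl)-2-phenyl-3,4-dihydro-2H-pyran-3-yl acetate (vinylketene, not isolated) | CC(=O)O[C@H]1C(=O)C=C(C=C=O)O[C@@H]1c1ccccc1 | intermediate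
21 | (2R,3R)-6-[3-(3-methylbut-2-enyl)-4-oxo-2-(triisopropylsilyloxy)cyclobut-2-en-1-yl]-4-oxo-2-phenyl-3,4-dihydro-2H-pyran-3-yl acetate (both epimers at the cyclobutene sp3 carbon, not isolated) | CC(=O)O[C@H]1C(=O)C=C(C2C(=O)C(CC=C(C)C)=C2O[Si](C(C)C)(C(C)C)C(C)C)O[C@@H]1c1ccccc1 | intermediate
22 | (2R,3R)-6-[3-(3-methylbut-2-enyl)-4-oxo-2-(triisopropylsilyloxy)buta-1,3-dienyl]-4-oxo-2-phenyl-3,4-dihydro-2H-pyran-3-yl acetate (dienylketene; the isomer with ketene and pyranone cis on the enol ether double bond cyclises; not isolated) | CC(=O)O[C@H]1C(=O)C=C(C=C(O[Si](C(C)C)(C(C)C)C(C)C)C(CC=C(C)C)=C=O)O[C@@H]1c1ccccc1 | intermediate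
23 | (2R,3R)-6-(3-methylbut-2-enyl)-4,5-dioxo-2-phenyl-7-(triisopropylsilyloxy)-3,4,4a,5-tetrahydro-2H-chromen-3-yl acetate (cyclohexadienone, both C4a epimers, not isolated) | CC(=O)O[C@H]1C(=O)C2C(=O)C(CC=C(C)C)=C(O[Si](C(C)C)(C(C)C)C(C)C)C=C2O[C@@H]1c1ccccc1 | intermediate
24 | (2R,3R)-5-hydroxy-6-(3-methylbut-2-enyl)-4-oxo-2-phenyl-7-(triisopropylsilyloxy)chroman-3-yl acetate | CC(=O)O[C@H]1C(=O)c2c(cc(O[Si](C(C)C)(C(C)C)C(C)C)c(CC=C(C)C)c2O)O[C@@H]1c1ccccc1 | intermediate
25 | (2R,3R)-5,7-dihydroxy-6-(3-methylbut-2-enyl)-4-oxo-2-phenylchroman-3-yl acetate | CC(=O)O[C@H]1C(=O)c2c(cc(O)c(CC=C(C)C)c2O)O[C@@H]1c1ccccc1 | target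

**Step count and risk**

Total: 12 steps. Longest linear sequence: 10 steps (steps 1–8, 11, 12); the siloxyalkyne branch is steps 9–10.

Steps most likely to fail:

1. Step 11 (key step). The dihydropyranone enone and the flavanone product absorb in the same region as the diazo ketone, so light may be wasted or enone–alkyne photocycloaddition may compete. Ketene 20 may also be lost by dimerisation or by acylating the phenol of 24, and the 4π/6π cascade may stall at cyclobutenone 21. The fallback generates the same ketene in the dark, setting out from 13. Wolff rearrangement under silver catalysis with water as trap (PhCO2Ag, dioxane/H2O, ultrasound, rt) should give 2-[(2R,3R)-3-acetoxy-4-oxo-2-phenyl-3,4-dihydro-2H-pyran-6-yl]acetic acid F1. (COCl)2 with catalytic DMF converts it into 2-[(2R,3R)-3-acetoxy-4-oxo-2-phenyl-3,4-dihydro-2H-pyran-6-yl]acetyl chloride F2. Slow addition of iPr2NEt to F2 and excess 19 in toluene at 0 °C dehydrochlorinates F2 to ketene 20, where the fallback comes back to the route. Thermal [2+2] addition gives 21, which can be isolated, and heating at 80–110 °C completes the passage through 22 and 23 to 24.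

2. Step 8. Diazomethane may add as a 1,3-dipole to the C5=C6 bond, which is activated by two carbonyl groups, instead of being acylated, and HCl that is not scavenged would turn the product into a chloromethyl ketone. The fallback avoids diazomethane by a Nef isocyanide reaction and sets out from acid chloride 12. N-Isocyanoiminotriphenylphosphorane inserts its isocyanide carbon into the C–Cl bond (CH2Cl2, rt) to give (2R,3R)-6-[2-chloro-2-(triphenylphosphoranylidenehydrazinylidene)acetyl]-4-oxo-2-phenyl-3,4-dihydro-2H-pyran-3-yl acetate F3. Hydrolysis of the iminophosphorane with water gives (2R,3R)-6-(2-chloro-2-hydrazinylideneacetyl)-4-oxo-2-phenyl-3,4-dihydro-2H-pyran-3-yl acetate F4. Loss of HCl with iPr2NH and ZnBr2 at 0 °C then gives the diazo ketone, and the fallback comes back to the route at 13.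

3. Step 6. Facial selectivity in the acetate transfer at C3 may be insufficient. The manganese enolate may also open the ring by β-elimination of O1, which would erode C2, or the product may lose acetic acid to give the 4-pyranone. The fallback is a Rubottom oxidation that sets out from 9. Soft enolisation (Et3SiOTf, Et3N, CH2Cl2, −78 → 0 °C) gives tert-butyl (S)-2-phenyl-4-(triethylsilyloxy)-2H-pyran-6-carboxylate F5 without a free enolate. Dimethyldioxirane (acetone/CH2Cl2, −40 °C) epoxidises the electron-rich C3=C4 bond from the face opposite the phenyl group, and mild acid work-up gives tert-butyl (2R,3R)-3-hydroxy-4-oxo-2-phenyl-3,4-dihydro-2H-pyran-6-carboxylate F6. Ac2O and pyridine at 0 °C acetylate F6, and the fallback comes back to the route at 10. A cis-containing mixture could be equilibrated toward trans under acid catalysis, since C3 is epimerisable.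

Further compounds

F1 | step 11 | 2-[(2R,3R)-3-acetoxy-4-oxo-2-phenyl-3,4-dihydro-2H-pyran-6-yl]acetic acid | CC(=O)O[C@H]1C(=O)C=C(CC(=O)O)O[C@@H]1c1ccccc1
F2 | step 11 | 2-[(2R,3R)-3-acetoxy-4-oxo-2-phenyl-3,4-dihydro-2H-pyran-6-yl]acetyl chloride | CC(=O)O[C@H]1C(=O)C=C(CC(=O)Cl)O[C@@H]1c1ccccc1
F3 | step 8 | (2R,3R)-6-[2-chloro-2-(triphenylphosphoranylidenehydrazinylidene)acetyl]-4-oxo-2-phenyl-3,4-dihydro-2H-pyran-3-yl acetate | CC(=O)O[C@H]1C(=O)C=C(C(=O)C(Cl)=NN=P(c2ccccc2)(c2ccccc2)c2ccccc2)O[C@@H]1c1ccccc1
F4 | step 8 | (2R,3R)-6-(2-chloro-2-hydrazinylideneacetyl)-4-oxo-2-phenyl-3,4-dihydro-2H-pyran-3-yl acetate | CC(=O)O[C@H]1C(=O)C=C(C(=O)C(Cl)=NN)O[C@@H]1c1ccccc1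
F5 | step 6 | tert-butyl (S)-2-phenyl-4-(triethylsilyloxy)-2H-pyran-6-carboxylate | CC(C)(C)OC(=O)C1=CC(O[Si](CC)(CC)CC)=C[C@@H](c2ccccc2)O1
F6 | step 6 | tert-butyl (2R,3R)-3-hydroxy-4-oxo-2-phenyl-3,4-dihydro-2H-pyran-6-carboxylate | O[C@H]1C(=O)C=C(C(=O)OC(C)(C)C)O[C@@H]1c1ccccc1
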